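**Plan**

1. The target is 3-hydroxy-2-methyl-5-nonadecyl-1,4-benzoquinone (ring: C1=O, C2–CH3, C3–OH, C4=O, C5–C19H39, C6–H). It has no stereocentre and no stereogenic double bond, so no stereochemistry has to be set.
2. Enabling feature: the ring is a masked 2-methyl-5-alkylresorcinol, with the oxygens on C1 and C3 flanking the C2 methyl. C2(CH3)=C3(O) therefore maps onto a polarised ynol ether and C1–C6–C5–C4 onto a vinylketene, while the C4 oxygen can be added last, para to the C1 phenol.
3. Retrosynthesis: the O3 silyl group and the C4 oxygen are removed first (quinone to 3-silyloxyphenol). Then C1–C2 and C3–C4 are cut together (benzannulation of a cyclobutenone with a siloxyalkyne). The cyclobutenone is cut to dichloroketene plus henicos-1-yne, and the chain to acetylide plus 1-bromononadecane.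
4. Forward: the chain is joined (step 1), the four-membered ring is made and dechlorinated (steps 2–3), the siloxyalkyne is made (step 4), the benzene ring arises in one operation (step 5), then oxidation to the quinone (step 6) and desilylation (step 7).

Key step: step 5

Remark: the side chain is read from the SMILES as an unbranched nonadecyl (C19) group, and the compound is treated as its 3-hydroxy-1,4-quinone tautomer.

**Step 1**
Reactants: 1 1-bromononadecane; 2 lithium acetylide–ethylenediamine complex
Product: 3 henicos-1-yne
Conditions: DMSO/THF, 10 °C → rt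
Reagents that add atoms: none
Why: SN2 alkylation of an acetylide by an unhindered primary bromide in a dipolar aprotic medium should give the terminal alkyne, the diamine complex keeping the acetylide monomeric and limiting elimination.

**Step 2**
Reactants: 3 henicos-1-yne; 4 trichloroacetyl chloride
Product: 6 4,4-dichloro-3-nonadecylcyclobut-2-en-1-one, via dichloroketene 5 (not isolated)
Conditions: Zn(Cu) couple, Et2O/DME, rt
Reagents that add atoms: none
Why: Ketene–alkyne [2+2] cycloaddition of dichloroketene generated in situ by zinc dechlorination should place the ketene carbonyl carbon on the unsubstituted alkyne terminus and so the chain on C3, with DME binding the ZnCl2 that would otherwise degrade the product.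

**Step 3**
Reactants: 6 4,4-dichloro-3-nonadecylcyclobut-2-en-1-one
Product: 7 3-nonadecylcyclobut-2-en-1-one
Conditions: Zn dust, AcOH, TMEDA, EtOH/THF, 0 °C → rt
Reagents that add atoms: none
Why: Reductive dechlorination of an α,α-dichloroketone by zinc through zinc enolates that AcOH protonates should remove both chlorines, the TMEDA buffer sparing the strained enone from isomerisation and ring opening.

**Step 4**
Reactants: 8 prop-1-yn-1-yllithium
Product: 10 triisopropyl(prop-1-yn-1-yloxy)silane, via lithium prop-1-yn-1-olate 9 (not isolated)
Conditions: t-BuOOH, LiN(SiMe3)2, THF, −78 °C; then 8, −78 → 0 °C; then i-Pr3SiOTf, −78 °C → rt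
Reagents that add atoms: tert-butyl hydroperoxide, CC(C)(C)OO; triisopropylsilyl trifluoromethanesulfonate, CC(C)[Si](C(C)C)(C(C)C)OS(=O)(=O)C(F)(F)F
Why: Electrophilic oxygenation of a lithium acetylide by lithium tert-butyl peroxide should give the ynolate, which the bulky silyl triflate traps on oxygen to give the silyl ynol ether.

**Step 5**
Reactants: 7 3-nonadecylcyclobut-2-en-1-one; 10 triisopropyl(prop-1-yn-1-yloxy)silane (1.5 equiv)
Product: 15 2-methyl-5-nonadecyl-3-[(triisopropylsilyl)oxy]phenol, via vinylketene 11 (not isolated), via 4-vinylcyclobutenone adduct 12 (not isolated), via dienylketene 13 (not isolated), via cyclohexa-2,4-dienone 14 (not isolated)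
Conditions: toluene, 80 °C → 110 °C
Reagents that add atoms: none
Why: Thermal 4π-electrocyclic opening of 7 should give vinylketene 11, whose ketene C=C adds in a [2+2] cycloaddition to the electron-rich triple bond of 10; 4π-opening of the resulting cyclobutenone 12 gives dienylketene 13, which closes by 6π-electrocyclisation to dienone 14 and tautomerises to phenol 15 (Danheiser benzannulation, the closest known reaction type, established for 2,5-dialkylresorcinol monoethers). The transient four-membered ring of 12 is closed by the ketene–alkyne [2+2] cycloaddition and the six-membered ring by disrotatory 6π-electrocyclisation that re-forms the original C1–C6 bond, so the net new bonds are C1–C2 and C3–C4. No stereocentre survives, because the sp3 carbon of 12 and the CH2 of 14 are erased on aromatisation. The step needs one regiochemical outcome, and the polarity of the partners secures it: the nucleophilic methyl-bearing carbon of the ynol ether bonds to the electrophilic ketene carbon and the oxygen-bearing carbon to the ketene terminus, which puts the methyl ortho and the silyloxy group meta to the new phenol OH, with the chain on C5. Excess 10 should keep the vinylketene from acylating the phenol, and a 1,3-silyl shift would be harmless because the parent resorcinol is symmetrical.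

**Step 6**
Reactants: 15 2-methyl-5-nonadecyl-3-[(triisopropylsilyl)oxy]phenol
Product: 16 2-methyl-5-nonadecyl-3-[(triisopropylsilyl)oxy]cyclohexa-2,5-diene-1,4-dione
Conditions: (KSO3)2NO (2.5 equiv), aq. KH2PO4, methyltrioctylammonium chloride (cat.), CH2Cl2/H2O, rt
Reagents that add atoms: potassium nitrosodisulfonate (Fremy's salt), [K+].[K+].[O]N(S(=O)(=O)[O-])S(=O)(=O)[O-]
Why: In this Teuber oxidation the phenoxyl radical formed by the first nitroxide should be trapped at the free para carbon C4 by the second and lose imidodisulfonate to give the p-quinone, as with 3-alkoxy-5-alkylphenols, and trapping at the free ortho carbon C6 would lead after step 7 to a tautomer of the same hydroxyquinone.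

**Step 7**
Reactants: 16 2-methyl-5-nonadecyl-3-[(triisopropylsilyl)oxy]cyclohexa-2,5-diene-1,4-dione
Product: 17 capiquinone C (3-hydroxy-2-methyl-5-nonadecylcyclohexa-2,5-diene-1,4-dione)
Conditions: aq. HF (48%), MeCN/THF, 0 °C → rt
Reagents that add atoms: none
Why: Fluoride cleavage of the Si–O bond of a vinylogous silyl ester (silyl ether deprotection) should release the acidic hydroxyquinone under non-basic conditions that spare the quinone.

**Compound list**

1 | 1-bromononadecane | CCCCCCCCCCCCCCCCCCCBr | starting material
2 | lithium acetylide–ethylenediamine complex | [Li+].[C-]#C.NCCN | starting material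
3 | henicos-1-yne | CCCCCCCCCCCCCCCCCCCC#C | intermediate
4 | trichloroacetyl chloride | ClC(Cl)(Cl)C(Cl)=O | starting material
5 | dichloroketene | ClC(Cl)=C=O | intermediate (not isolated)
6 | 4,4-dichloro-3-nonadecylcyclobut-2-en-1-one | CCCCCCCCCCCCCCCCCCCC1=CC(=O)C1(Cl)Cl | intermediate
7 | 3-nonadecylcyclobut-2-en-1-one | CCCCCCCCCCCCCCCCCCCC1=CC(=O)C1 | intermediate
8 | prop-1-yn-1-yllithium | [Li+].[C-]#CC | starting material
9 | lithium prop-1-yn-1-olate | CC#C[O-].[Li+] | intermediate (not isolated)
10 | triisopropyl(prop-1-yn-1-yloxy)silane | CC#CO[Si](C(C)C)(C(C)C)C(C)C | intermediate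
11 | 3-methylidenedocos-1-en-1-one (vinylketene) | CCCCCCCCCCCCCCCCCCCC(=C)C=C=O | intermediate (not isolated)
12 | 4-(henicos-1-en-2-yl)-2-methyl-3-[(triisopropylsilyl)oxy]cyclobut-2-en-1-one (racemic) | CCCCCCCCCCCCCCCCCCCC(=C)C1C(=O)C(C)=C1O[Si](C(C)C)(C(C)C)C(C)C | intermediate (not isolated)
13 | (3E)-2-methyl-5-methylidene-3-[(triisopropylsilyl)oxy]tetracosa-1,3-dien-1-one (dienylketene) | CCCCCCCCCCCCCCCCCCCC(=C)/C=C(O[Si](C(C)C)(C(C)C)C(C)C)\C(C)=C=O | intermediate (not isolated)
14 | 2-methyl-5-nonadecyl-3-[(triisopropylsilyl)oxy]cyclohexa-2,4-dien-1-one | CCCCCCCCCCCCCCCCCCCC1=CC(O[Si](C(C)C)(C(C)C)C(C)C)=C(C)C(=O)C1 | intermediate (not isolated)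
15 | 2-methyl-5-nonadecyl-3-[(triisopropylsilyl)oxy]phenol | CCCCCCCCCCCCCCCCCCCc1cc(O)c(C)c(O[Si](C(C)C)(C(C)C)C(C)C)c1 | intermediate
16 | 2-methyl-5-nonadecyl-3-[(triisopropylsilyl)oxy]cyclohexa-2,5-diene-1,4-dione | CCCCCCCCCCCCCCCCCCCC1=CC(=O)C(C)=C(O[Si](C(C)C)(C(C)C)C(C)C)C1=O | intermediate
17 | capiquinone C (3-hydroxy-2-methyl-5-nonadecylcyclohexa-2,5-diene-1,4-dione) | CCCCCCCCCCCCCCCCCCCC1=CC(=O)C(C)=C(O)C1=O | target

Total step count: 7. Longest linear sequence: 6 steps (steps 1, 2, 3, 5, 6, 7).

**Steps most likely to fail**

Step 5. Capture of the vinylketene by the siloxyalkyne may lose out to its dimerisation or to O-acylation of the phenol already formed, and the heat-sensitive siloxyalkyne may decompose before the [2+2] event. The fallback abandons the annulation and attaches the chain to a preformed arene. It sets out from 1, which with Mg in THF should give nonadecylmagnesium bromide F1. Kumada coupling of this with commercial 5-bromo-1,3-dimethoxy-2-methylbenzene under PdCl2(dppf) catalysis in THF at reflux should give 1,3-dimethoxy-2-methyl-5-nonadecylbenzene F2. BBr3 in CH2Cl2 (−78 °C → rt) should then give the symmetrical 2-methyl-5-nonadecylbenzene-1,3-diol F3. Teuber oxidation of this resorcinol with (KSO3)2NO in buffered aqueous THF should give the hydroxyquinone whichever free ring position is attacked. The fallback comes back to the route at 17.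

Step 4. The peroxide may over-oxidise the acetylide or the ynolate, silylation may occur on carbon to give a silylketene, and the small silyl ynol ether may hydrolyse during isolation. The fallback carries the C3 oxygen as an ethyl ether and unmasks it by vinylogous ester hydrolysis. It sets out from 7, which is heated with commercial 1-ethoxyprop-1-yne in toluene (80 → 110 °C) in the same benzannulation to give 3-ethoxy-2-methyl-5-nonadecylphenol F4. Oxidation with (KSO3)2NO as in step 6 should give 3-ethoxy-2-methyl-5-nonadecylcyclohexa-2,5-diene-1,4-dione F5. Hydrolysis with 70% HClO4 in aqueous dioxane at rt then comes back to the route at 17.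

Step 6. Radical trapping at the para carbon, which is flanked by the silyloxy group and the chain, may be slow, leaving room for phenoxyl coupling, premature loss of the silyl group and over-oxidation. The fallback oxygenates the unhindered ortho carbon by a two-electron path and relies on the hidden symmetry of the ring. It sets out from 15, which with IBX in DMF at rt should give 3-methyl-6-nonadecyl-4-[(triisopropylsilyl)oxy]cyclohexa-3,5-diene-1,2-dione F6. Desilylation with aq. HF in MeCN/THF should release 4-hydroxy-3-methyl-6-nonadecylcyclohexa-3,5-diene-1,2-dione F7, the prototropic tautomer of the target, which should settle as the 3-hydroxy-1,4-quinone. The fallback comes back to the route at 17.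

**Further compounds**

F1 | step 5 | nonadecylmagnesium bromide | CCCCCCCCCCCCCCCCCCC[Mg]Br
F2 | step 5 | 1,3-dimethoxy-2-methyl-5-nonadecylbenzene | CCCCCCCCCCCCCCCCCCCc1cc(OC)c(C)c(OC)c1
F3 | step 5 | 2-methyl-5-nonadecylbenzene-1,3-diol | CCCCCCCCCCCCCCCCCCCc1cc(O)c(C)c(O)c1
F4 | step 4 | 3-ethoxy-2-methyl-5-nonadecylphenol | CCCCCCCCCCCCCCCCCCCc1cc(O)c(C)c(OCC)c1
F5 | step 4 | 3-ethoxy-2-methyl-5-nonadecylcyclohexa-2,5-diene-1,4-dione | CCCCCCCCCCCCCCCCCCCC1=CC(=O)C(C)=C(OCC)C1=O
F6 | step 6 | 3-methyl-6-nonadecyl-4-[(triisopropylsilyl)oxy]cyclohexa-3,5-diene-1,2-dione | CCCCCCCCCCCCCCCCCCCC1=CC(O[Si](C(C)C)(C(C)C)C(C)C)=C(C)C(=O)C1=O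
F7 | step 6 | 4-hydroxy-3-methyl-6-nonadecylcyclohexa-3,5-diene-1,2-dione | CCCCCCCCCCCCCCCCCCCC1=CC(O)=C(C)C(=O)C1=O
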